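**Retrosynthetic overview**
- The strategy rests on C6 of the 2-pyranone ring, which carries the phenyl ring. In the 6-unsubstituted pyranone, C6–H is the only ring C–H on a carbon bonded to ring oxygen O1, and C3 is blocked by the quaternary 2-methylbut-3-en-2-yl group.
- The C6–phenyl bond is cut last among the C–C bonds: C6–H zincation of a 4-O-protected pyranone, then Negishi coupling with iodobenzene.
- The O4 ester is cut to 3-hydroxy-3-methylbutanoic acid, used as its O-triethylsilyl ether; O4 is carried through the coupling as a 4-methoxybenzyl ether.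
- The pyranone, the only ring that is built, is closed first (O1–C2 lactonisation) from methyl 3,3-dimethylpent-4-enoate after C-acetylation and formylation. The phenyl ring is attached, not formed.

Key step: step 5

Remark on the chemistry: the target has no stereocentre. C2 of the open-chain intermediates 2 and 3 is racemic and becomes the sp2 carbon C3 of the pyranone. Compound 3 is drawn as the keto aldehyde, although enol tautomers should dominate.

**Route**

Step 1
Reactants: 1 methyl 3,3-dimethylpent-4-enoate
Product: 2 methyl 2-acetyl-3,3-dimethylpent-4-enoate (racemic)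
Conditions: LiN(iPr)2 (2.0 equiv), 1 (2.0 equiv), THF, −78 °C; AcCl (1.0 equiv), −78 → 0 °C; aq. NH4Cl
Reagents that add atoms: acetyl chloride, CC(=O)Cl
Why: Claisen-type C-acylation of a lithium ester enolate by an acid chloride, in which the second equivalent of enolate takes up the proton of the more acidic keto ester 2, so that this half of 1 is recovered and reused.

Step 2
Reactants: 2 methyl 2-acetyl-3,3-dimethylpent-4-enoate
Product: 3 methyl 2-(2-methylbut-3-en-2-yl)-3,5-dioxopentanoate (racemic, used crude)
Conditions: LiN(iPr)2 (2.3 equiv), THF, −78 → 0 °C; HCO2Et (1.3 equiv), −78 → 0 °C; cold 1 M HCl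
Reagents that add atoms: ethyl formate, CCOC=O
Why: Claisen formylation of a β-keto ester dianion, in which the acetyl methyl carbon is the reacting terminus whether or not the hindered C2–H is removed first, and the formyl ketone is withdrawn from the equilibrium as its chelated enolate.

Step 3
Reactants: 3 methyl 2-(2-methylbut-3-en-2-yl)-3,5-dioxopentanoate
Product: 4 4-hydroxy-3-(2-methylbut-3-en-2-yl)-2H-pyran-2-one
Conditions: DBU (1.5 equiv), PhMe, 80 °C; 1 M HCl wash
Reagents that add atoms: none
Why: Base-mediated lactonisation of a 5-hydroxy-3-oxopent-4-enoate, in which the C5 enolate oxygen attacks the methyl ester (6-exo-trig acyl substitution), methanol leaves and the ring tautomerises to the 4-hydroxy-2-pyranone; strong acid is avoided because it could add the 4-hydroxyl to the vinyl group.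

Step 4
Reactants: 4 4-hydroxy-3-(2-methylbut-3-en-2-yl)-2H-pyran-2-one
Product: 5 4-[(4-methoxybenzyl)oxy]-3-(2-methylbut-3-en-2-yl)-2H-pyran-2-one
Conditions: 4-methoxybenzyl chloride (1.2 equiv), K2CO3 (1.5 equiv), n-Bu4NI (cat.), DMF, 25 → 50 °C
Reagents that add atoms: 4-methoxybenzyl chloride, COc1ccc(CCl)cc1
Why: Williamson O-alkylation of a vinylogous acid in which C-alkylation is excluded because C3 is fully substituted, the 4-alkoxy-2-pyranone being the expected main product under K2CO3 in DMF and any 2-alkoxy-4-pyranone isomer being separable by chromatography.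

Step 5
Reactants: 5 4-[(4-methoxybenzyl)oxy]-3-(2-methylbut-3-en-2-yl)-2H-pyran-2-one; 6 iodobenzene
Product: 8 4-[(4-methoxybenzyl)oxy]-3-(2-methylbut-3-en-2-yl)-6-phenyl-2H-pyran-2-one, via pyranon-6-ylzinc chloride 7 (not isolated)
Conditions: TMPZnCl·LiCl (1.3 equiv), THF, 25 °C; then 6 (1.2 equiv), Pd(dba)2 (3 mol %), P(2-furyl)3 (6 mol %), 25 → 50 °C
Reagents that add atoms: none
Why: Proposed new method: the hindered amide of (2,2,6,6-tetramethylpiperidin-1-yl)zinc chloride–lithium chloride should remove C6–H, which is acidified by the adjacent ring oxygen O1 and lies at the δ-terminus of the C2 carbonyl, to give the covalent C6–zinc species 7, which is too weakly nucleophilic to add to or open the lactone. Oxidative addition of iodobenzene to zerovalent palladium, transmetallation from zinc and reductive elimination should then form the C6–phenyl bond. The closest known reaction type is the C–H zincation of chromones, pyridones, uracils and coumarins with TMP-zinc bases followed by Negishi arylation; a 6-unsubstituted 2-pyranone is not an established substrate. No ring is closed and no stereocentre is formed. The step needs metallation at C6 and not at C5: C3 is blocked by the quaternary group, and C5–H lacks the activation by O1 and sits beside the bulky 4-methoxybenzyloxy group. Transmetallation should outrun Heck-type insertion into the vinyl group, which is shielded by the neighbouring quaternary carbon, and the benzylic C–O bond should not add to zerovalent palladium at this temperature with the weak-donor phosphine.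

Step 6
Reactants: 8 4-[(4-methoxybenzyl)oxy]-3-(2-methylbut-3-en-2-yl)-6-phenyl-2H-pyran-2-one
Product: 9 4-hydroxy-3-(2-methylbut-3-en-2-yl)-6-phenyl-2H-pyran-2-one
Conditions: CF3CO2H (10 vol %), 1,3,5-trimethoxybenzene (3 equiv), CH2Cl2, 0 °C; toluene co-evaporation
Reagents that add atoms: none
Why: Acidolysis of a 4-methoxybenzyl ether whose oxygen belongs to a vinylogous acid, so that it should ionise as readily as a 4-methoxybenzyl ester (SN1), the benzylic cation being trapped by Friedel–Crafts alkylation of 1,3,5-trimethoxybenzene while cold dilute acid leaves the monosubstituted alkene unprotonated; oxidative cleavage with DDQ is not chosen because this electron-poor ether should react sluggishly.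

Step 7
Reactants: 10 3-hydroxy-3-methylbutanoic acid
Product: 12 3-methyl-3-[(triethylsilyl)oxy]butanoic acid, via bis(triethylsilyl) derivative 11 (not isolated)
Conditions: Et3SiOTf (2.3 equiv), 2,6-lutidine (3 equiv), CH2Cl2, −78 → 0 °C; then THF/H2O, pH 5 phosphate buffer, 25 °C
Reagents that add atoms: triethylsilyl trifluoromethanesulfonate, CC[Si](CC)(CC)OS(=O)(=O)C(F)(F)F
Why: Silylation of the tertiary alcohol and the acid with a silyl triflate, followed by selective hydrolysis of the labile silyl ester, which the more robust tertiary triethylsilyl ether should survive.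

Step 8
Reactants: 9 4-hydroxy-3-(2-methylbut-3-en-2-yl)-6-phenyl-2H-pyran-2-one; 12 3-methyl-3-[(triethylsilyl)oxy]butanoic acid
Product: 13 3-(2-methylbut-3-en-2-yl)-2-oxo-6-phenyl-2H-pyran-4-yl 3-methyl-3-[(triethylsilyl)oxy]butanoate
Conditions: DCC (1.3 equiv), DMAP (0.2 equiv), CH2Cl2, 0 → 25 °C
Reagents that add atoms: none
Why: Steglich esterification at O4, in which the usual DMAP-mediated acyl shift of 4-acyloxy-2-pyranones from oxygen to C3 cannot occur because C3 is fully substituted.

Step 9
Reactants: 13 3-(2-methylbut-3-en-2-yl)-2-oxo-6-phenyl-2H-pyran-4-yl 3-methyl-3-[(triethylsilyl)oxy]butanoate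
Product: 14 3-(2-methylbut-3-en-2-yl)-2-oxo-6-phenyl-2H-pyran-4-yl 3-hydroxy-3-methylbutanoate (CNP0160044.0)
Conditions: HF·pyridine, pyridine, THF, 0 °C
Reagents that add atoms: none
Why: Fluoride-mediated Si–O cleavage under buffered, non-nucleophilic conditions that should spare the activated enol ester and the lactone.

**Compound list**
1 | methyl 3,3-dimethylpent-4-enoate | C=CC(C)(C)CC(=O)OC | starting material
2 | methyl 2-acetyl-3,3-dimethylpent-4-enoate (racemic) | C=CC(C)(C)C(C(C)=O)C(=O)OC | intermediate
3 | methyl 2-(2-methylbut-3-en-2-yl)-3,5-dioxopentanoate (racemic, enol tautomers) | C=CC(C)(C)C(C(=O)OC)C(=O)CC=O | intermediate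
4 | 4-hydroxy-3-(2-methylbut-3-en-2-yl)-2H-pyran-2-one | C=CC(C)(C)c1c(O)ccoc1=O | intermediate
5 | 4-[(4-methoxybenzyl)oxy]-3-(2-methylbut-3-en-2-yl)-2H-pyran-2-one | C=CC(C)(C)c1c(OCc2ccc(OC)cc2)ccoc1=O | intermediate
6 | iodobenzene | Ic1ccccc1 | starting material
7 | [4-[(4-methoxybenzyl)oxy]-3-(2-methylbut-3-en-2-yl)-2-oxo-2H-pyran-6-yl]zinc chloride (LiCl complex, not isolated) | C=CC(C)(C)c1c(OCc2ccc(OC)cc2)cc([Zn]Cl)oc1=O | intermediate
8 | 4-[(4-methoxybenzyl)oxy]-3-(2-methylbut-3-en-2-yl)-6-phenyl-2H-pyran-2-one | C=CC(C)(C)c1c(OCc2ccc(OC)cc2)cc(-c2ccccc2)oc1=O | intermediate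
9 | 4-hydroxy-3-(2-methylbut-3-en-2-yl)-6-phenyl-2H-pyran-2-one | C=CC(C)(C)c1c(O)cc(-c2ccccc2)oc1=O | intermediate
10 | 3-hydroxy-3-methylbutanoic acid | CC(C)(O)CC(=O)O | starting material
11 | triethylsilyl 3-methyl-3-[(triethylsilyl)oxy]butanoate (not isolated) | CC[Si](CC)(CC)OC(C)(C)CC(=O)O[Si](CC)(CC)CC | intermediate
12 | 3-methyl-3-[(triethylsilyl)oxy]butanoic acid | CC[Si](CC)(CC)OC(C)(C)CC(=O)O | intermediate
13 | 3-(2-methylbut-3-en-2-yl)-2-oxo-6-phenyl-2H-pyran-4-yl 3-methyl-3-[(triethylsilyl)oxy]butanoate | C=CC(C)(C)c1c(OC(=O)CC(C)(C)O[Si](CC)(CC)CC)cc(-c2ccccc2)oc1=O | intermediate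
14 | 3-(2-methylbut-3-en-2-yl)-2-oxo-6-phenyl-2H-pyran-4-yl 3-hydroxy-3-methylbutanoate | C=CC(C)(C)c1c(OC(=O)CC(C)(C)O)cc(-c2ccccc2)oc1=O | target

**Step count**
Total: 9 steps. Longest linear sequence: 8 steps (steps 1 to 6, 8 and 9); step 7 is a one-step side branch.

**Steps most likely to fail**

Step 5 (key step). Deprotonation of C6–H by the mild zinc amide may be slow or incomplete, metallation may drift to C5 next to the ether oxygen, or the vinyl group may be consumed by Heck-type insertion during the coupling. The fallback uses known dianion acylation and lactonisation and sets out from 2. The dianion of 2 (LiN(iPr)2, 2.3 equiv, THF, −78 → 0 °C) would be acylated at the acetyl methyl carbon with methyl benzoate to give methyl 2-(2-methylbut-3-en-2-yl)-3,5-dioxo-5-phenylpentanoate F1. Heating F1 with DBU in toluene should lactonise it to 9, where the route is rejoined; steps 2 to 6 then fall away.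

Step 2. The hindered keto ester may be deprotonated incompletely, and the free formyl ketone may self-condense during work-up before it is lactonised. The fallback sets out from 2 and carries the formyl carbon in masked form. Heating 2 with N,N-dimethylformamide dimethyl acetal (neat, 100 °C) should condense the acetyl methyl group to methyl (4E)-5-(dimethylamino)-2-(2-methylbut-3-en-2-yl)-3-oxopent-4-enoate F2. Warming F2 in aqueous acetic acid (80 °C) should hydrolyse the vinylogous amide and lactonise in the same flask to 4, where the route is rejoined; steps 2 and 3 are replaced.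

Step 1. O-acylation of the hindered enolate and proton transfer from acetyl chloride (ketene formation) may cut down C-acylation. The fallback sets out from 1 and splits the acylation into an aldol addition and an oxidation. The lithium enolate of 1 (LiN(iPr)2, THF, −78 °C) would be added to acetaldehyde to give methyl 2-(1-hydroxyethyl)-3,3-dimethylpent-4-enoate F3 as a mixture of racemic diastereomers. Oxidation of F3 with Dess–Martin periodinane (CH2Cl2, NaHCO3, 25 °C) should give 2, where the route is rejoined.

**Further compounds**
F1 | step 5 | methyl 2-(2-methylbut-3-en-2-yl)-3,5-dioxo-5-phenylpentanoate (racemic) | C=CC(C)(C)C(C(=O)OC)C(=O)CC(=O)c1ccccc1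
F2 | step 2 | methyl (4E)-5-(dimethylamino)-2-(2-methylbut-3-en-2-yl)-3-oxopent-4-enoate (racemic) | C=CC(C)(C)C(C(=O)OC)C(=O)/C=C/N(C)C
F3 | step 1 | methyl 2-(1-hydroxyethyl)-3,3-dimethylpent-4-enoate (mixture of racemic diastereomers) | C=CC(C)(C)C(C(C)O)C(=O)OC
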